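I ask which flask ends with the most side product at 8.0 h, and I reckon it from one yardstick, the rate of side product at full c(starting material), scaled by how each recipe holds up c(starting material) and c(partner).

| setting | elm | ash | oak | birch | red | violet | ochre | green |
|---|---|---|---|---|---|---|---|---|
| starting material | 10 mM | 10 mM | 10 mM | 15 mM | 10 mM | 10 mM (fed, over 6.0 h) | 10 mM (fed, over 1.5 h) | 10 mM |
| partner | 20 mM | 10 mM | 15 mM | 20 mM | 20.0 mM (fed, over 6.0 h) | 20.0 mM | 20.0 mM | 20.0 mM |
| remark | run made earlier | run made earlier | run made earlier | run made earlier | all else is in the flask from the start; the feed brings no volume worth counting | all else is in the flask from the start; the feed brings no volume worth counting | all else is in the flask from the start; the feed brings no volume worth counting | everything together at the start |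
| time |  |  |  |  | 8.0 h | 8.0 h | 8.0 h | 8.0 h |

| run | time / h | side product / % | target / % | starting material / % |
|---|---|---|---|---|
| elm | 1.00 | 5.7 | 1.2 | 87.9 |
| elm | 2.00 | 9.5 | 1.9 | 83.2 |
| elm | 3.00 | 14.7 | 2.5 | 79.3 |
| elm | 4.00 | 16.3 | 5.7 | 74.7 |
| elm | 5.00 | 18.9 | 6.0 | 71.0 |
| ash | 0.417 | 1.5 | 0.6 | 96.0 |
| ash | 1.33 | 4.1 | 2.5 | 92.6 |
| ash | 2.00 | 3.0 | 0.8 | 90.1 |
| ash | 3.00 | 6.6 | 3.5 | 87.8 |
| ash | 5.00 | 12.6 | 2.8 | 85.1 |
| oak | 0.417 | 2.0 | 0.1 | 91.8 |
| oak | 1.33 | 4.7 | 1.1 | 89.3 |
| oak | 2.00 | 7.2 | 2.8 | 85.6 |
| oak | 3.00 | 11.7 | 2.5 | 82.6 |
| oak | 5.00 | 15.8 | 2.8 | 76.6 |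
| birch | 1.00 | 5.9 | 1.1 | 87.0 |
| birch | 2.00 | 12.0 | 2.7 | 80.6 |
| birch | 3.00 | 16.6 | 3.6 | 75.8 |
| birch | 4.00 | 20.7 | 4.3 | 72.3 |
| birch | 5.00 | 25.2 | 3.4 | 66.8 |

(scatter of a reading: 1 percentage point)

* which flask leads in amount of side product, in percent of the starting material charged ("all alike" within 1.5 percentage points) (red / violet / ochre / green / all alike)
* how much side product is there at the end, in percent of the starting material charged: red
* how much side product is there at the end, in percent of the starting material charged: violet
* how much side product is there at the end, in percent of the starting material charged: ochre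
* how much side product is there at the end, in percent of the starting material charged: green

- percent here means starting material units held: one side product counts as two
- a reading or a percentage of target counts all its forms, free or not

From elm I take the side product at the last reading, divide it by that time and by the square of the mean fraction of starting material left, and call the result the yardstick g, the share of the charge going to side product per hour at full c(starting material), 0.0517 h⁻¹, an apparent second-order rate constant. Birch, reckoned the same way, gives 0.0725 h⁻¹, which is 1.40 times g for a charge 1.50 times as large, so I take the rate as second order in starting material. Ash, with 10 mM of partner, gives 0.569 of g, so partner counts as well.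

I draw the curve for green, which has elm's charges, from slope g. Elm's late fall, carried on, puts the starting material at about 58.5 % at the end, so in my reckoning the slope has bent to a third of its first value, 0.0177 h⁻¹, and the curve is still climbing. With the squared mean fraction 0.628, I reckon green at 26.0 %. Ochre runs behind green by half its feed time, which gives 24.7 %. A steady ramp has a mean square of a third of its top, so violet comes to 13.0 %. Red, taken as first order in partner, comes to 16.2 %.

The forecast names green, with green 28 %, ochre 26 %, red 22 % and violet 15 %: “the rate rises with partner”. Its red stands above mine.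

The flasks give green 26.0 %, which leads, then ochre 23.9 %, red 19.1 % and violet 15.5 %.

    starting material + partner ⇌ loose adduct (K = 3.80 M⁻¹, k = 28.0 M⁻¹ h⁻¹)
    loose adduct → target (k = 0.210 h⁻¹)
    partner + target ⇌ idle adduct, settled at all times (K = 480 M⁻¹)
    starting material + loose adduct → side product (k = 44.0 M⁻¹ h⁻¹)

At 4.00 h green held 74.8 % of starting material beside 4.78 % of loose adduct and had made 15.9 % of side product, while violet held 58.3 % beside 3.89 % and had made 2.80 %. Green's simulated end of 62.2 %, put into the reckoning with g, gives 27.2 % of side product. Violet's 15.5 % is worth 3.00 h at full charge. A violet flask charged with 4.0 mM of starting material ended at 80.8 % against 74.1 %, so scaling g by charge and those hours by the squared ratio gives 7.36 %, and that flask holds 7.26 %.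

The readings were generated by integration on assumed constants.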